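**Retrosynthetic overview**

- Feature: ring B of the apigenin unit (flavone numbering in each unit) is a 1,3,4-trisubstituted benzene. C1′ carries the pyranone carbon C2, C3′ carries C8 of the acacetin unit and C4′ carries OH. This is a 3-aryl-4-hydroxybenzoate, the arene that methyl coumalate (its C3–C6 plus the ester) forms with a 2-aryl ketene acetal after loss of CO2.
- Last disconnection: the apigenin pyranone is cut to the benzoate carbon and 2-hydroxy-4,6-bis(benzyloxy)acetophenone (Baker–Venkataraman rearrangement, cyclodehydration); five benzyl ethers fall in one final hydrogenolysis.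
- Key disconnection: ring B at C2′–C3′ and C4′–C5′ into methyl coumalate and the ketene bis(trimethylsilyl) acetal of the acacetin-8-ylacetic acid. The C3′–C8 biaryl bond is then only a benzylic bond of that acid.
- The acetic acid chain comes from an allyl group placed by Claisen rearrangement on the acetophenone before the acacetin pyranone is closed. Only one ortho position is open there, whereas a 7-allyloxy-5-hydroxyflavone could also deliver allyl to C6.
- Ring order: acacetin ring A (bought as phloroacetophenone), acacetin pyranone, apigenin ring B (key step), apigenin pyranone built on a second portion of the same acetophenone.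

Key step: step 9

Remark: the target has no stereocentre, and the C3′–C8 axis (three ortho substituents) is treated as freely rotating, since the structure given carries no axial descriptor.

**Route**

Step 1
Reactants: 1 2,4,6-trihydroxyacetophenone
Product: 2 1-[2,4-bis(benzyloxy)-6-hydroxyphenyl]ethanone (2-hydroxy-4,6-bis(benzyloxy)acetophenone)
Conditions: BnBr (2.1 equiv), K2CO3, DMF, rt
Reagents that add atoms: benzyl bromide, BrCc1ccccc1
Why: Williamson etherification alkylates the 4-OH and one ortho OH, while the remaining ortho OH is locked in a hydrogen bond to the acetyl carbonyl and should not react under carbonate conditions at room temperature.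

Step 2
Reactants: 2 1-[2,4-bis(benzyloxy)-6-hydroxyphenyl]ethanone; 3 allyl bromide
Product: 4 1-[2-(allyloxy)-4,6-bis(benzyloxy)phenyl]ethanone
Conditions: K2CO3, DMF, 60 °C
Reagents that add atoms: none
Why: Williamson etherification of the chelated phenol, which should yield to a reactive allylic halide in warm carbonate/DMF.

Step 3
Reactants: 4 1-[2-(allyloxy)-4,6-bis(benzyloxy)phenyl]ethanone
Product: 6 1-[3-allyl-4,6-bis(benzyloxy)-2-hydroxyphenyl]ethanone, via ortho-dienone 5 (not isolated)
Conditions: N,N-diethylaniline, 195 °C, argon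
Reagents that add atoms: none
Why: Aromatic Claisen rearrangement ([3,3]-sigmatropic shift): of the two ortho positions only C3 is free, because C1 carries the acetyl group, so the allyl group can only reach C3 and dienone 5 tautomerises to the chelated phenol.

Step 4
Reactants: 6 1-[3-allyl-4,6-bis(benzyloxy)-2-hydroxyphenyl]ethanone; 7 4-methoxybenzoyl chloride
Product: 8 1-[3-allyl-4,6-bis(benzyloxy)-2-hydroxyphenyl]-3-(4-methoxyphenyl)propane-1,3-dione
Conditions: LiN(SiMe3)2 (3.2 equiv), THF, −78 → −10 °C; 7, −78 °C → rt; aq. HCl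
Reagents that add atoms: none
Why: Direct C-acylation of the lithium dianion (phenoxide plus ketone enolate) of a 2-hydroxyacetophenone by an aroyl chloride, a one-flask equivalent of the Baker–Venkataraman sequence; any O-aroyl ester formed should rearrange to the same diketone under the excess base.

Step 5
Reactants: 8 1-[3-allyl-4,6-bis(benzyloxy)-2-hydroxyphenyl]-3-(4-methoxyphenyl)propane-1,3-dione
Product: 9 8-allyl-5,7-bis(benzyloxy)-4′-methoxyflavone
Conditions: NaOAc, AcOH, 110 °C
Reagents that add atoms: none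
Why: Cyclodehydration of the 1-(2-hydroxyaryl)-1,3-diketone (hemiketal formation, then loss of water) closes the pyranone; only one phenol is free, so the allyl group must end up at C8, and buffered acetic acid should spare the benzyl ethers and the alkene.

Step 6
Reactants: 9 8-allyl-5,7-bis(benzyloxy)-4′-methoxyflavone
Product: 11 [5,7-bis(benzyloxy)-4′-methoxyflavon-8-yl]acetaldehyde, via vicinal diol 10 (not isolated)
Conditions: OsO4 (cat.), NaIO4, 2,6-lutidine, dioxane/H2O, rt
Reagents that add atoms: osmium tetroxide, O=[Os](=O)(=O)=O (delivers the aldehyde oxygen; catalytic, restored by sodium periodate, [Na+].[O-]I(=O)(=O)=O)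
Why: Lemieux–Johnson oxidation: OsO4 should dihydroxylate the monosubstituted alkene far faster than the deactivated, trisubstituted C2–C3 double bond of the flavone, and NaIO4 cleaves diol 10 to the aldehyde, with 2,6-lutidine suppressing side reactions.

Step 7
Reactants: 11 [5,7-bis(benzyloxy)-4′-methoxyflavon-8-yl]acetaldehyde
Product: 12 [5,7-bis(benzyloxy)-4′-methoxyflavon-8-yl]acetic acid
Conditions: NaClO2, NaH2PO4, 2-methyl-2-butene, t-BuOH/THF/H2O, 0 °C → rt
Reagents that add atoms: sodium chlorite, [Na+].[O-]Cl=O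
Why: Pinnick oxidation converts the aldehyde into the acid under buffered conditions, with 2-methyl-2-butene trapping HOCl so that the electron-rich ring is not chlorinated.

Step 8
Reactants: 12 [5,7-bis(benzyloxy)-4′-methoxyflavon-8-yl]acetic acid
Product: 14 5,7-bis(benzyloxy)-8-[2,2-bis(trimethylsilyloxy)ethenyl]-4′-methoxyflavone (ketene bis(trimethylsilyl) acetal of 12), via trimethylsilyl ester 13 (not isolated)
Conditions: LiN(SiMe3)2 (1.0 equiv), Me3SiCl, THF, −78 → 0 °C; LiN(SiMe3)2 (1.2 equiv), −78 °C, then Me3SiCl, → rt; evaporation, dry toluene, filtration under argon; used crude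
Reagents that add atoms: chlorotrimethylsilane, C[Si](C)(C)Cl
Why: Silylation of the carboxylate gives ester 13, whose α-proton (activated by ester and aryl group) should be removed by the hindered, non-nucleophilic amide base without attack on the flavone, and O-silylation of the enolate gives the ketene acetal, which has no E/Z question because both oxygen substituents are the same.

Step 9
Reactants: 14 5,7-bis(benzyloxy)-8-[2,2-bis(trimethylsilyloxy)ethenyl]-4′-methoxyflavone; 15 methyl coumalate
Product: 19 methyl 3-[5,7-bis(benzyloxy)-4′-methoxyflavon-8-yl]-4-hydroxybenzoate, via bridged lactone cycloadduct 16 (not isolated), via cyclohexadiene 17 (not isolated), via aryl trimethylsilyl ether 18 (not isolated)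
Conditions: 15 (3 equiv), PhMe, 110 °C, sealed tube, argon; then 1 M HCl, THF, rt
Reagents that add atoms: none
Why: The electron-rich ketene acetal 14 and the electron-poor 2-pyrone 15 combine in an inverse-electron-demand Diels–Alder reaction across C3 and C6 of the pyrone (concerted but asynchronous, or stepwise through a zwitterion from attack at C6 that collapses by closure of the six-membered ring), giving bridged lactone 16. Retro-[4+2] loss of CO2 from 16 gives cyclohexadiene 17, 1,2-elimination of trimethylsilanol from its C(OSiMe3)2–CH pair aromatises the ring to silyl ether 18, and dilute acid frees the phenol. The closest known reaction type is the one-pot cycloaddition, decarboxylation and elimination of methyl coumalate with ketene dialkyl acetals and enol ethers, which gives 4-alkoxybenzoates; 14 belongs to that class but is bulkier at the nucleophilic carbon than the partners used so far. Ring B of the apigenin unit is closed by intermolecular [4+2] cycloaddition, which forms C2′–C3′ and C4′–C5′ together. The stereocentres of 16 and 17 are lost on aromatisation, so no stereocontrol is needed; the selectivity that matters is regiochemical and is secured by the pyrone, whose C6 is β to the ester and the δ-end of the dienyl lactone and therefore its most electrophilic carbon, so it takes the aryl-bearing nucleophilic carbon of 14 and places the aryl group meta and the oxygen para to the ester. Because both acetal oxygens carry the same silyl group, elimination in either sense leads to the same phenol.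

Step 10
Reactants: 19 methyl 3-[5,7-bis(benzyloxy)-4′-methoxyflavon-8-yl]-4-hydroxybenzoate
Product: 20 methyl 4-(benzyloxy)-3-[5,7-bis(benzyloxy)-4′-methoxyflavon-8-yl]benzoate
Conditions: BnBr, K2CO3, DMF, 50 °C
Reagents that add atoms: benzyl bromide, BrCc1ccccc1
Why: Williamson etherification masks the phenol as a benzyl ether, so that the later base-mediated steps meet no acidic phenol and one hydrogenolysis can end the route.

Step 11
Reactants: 20 methyl 4-(benzyloxy)-3-[5,7-bis(benzyloxy)-4′-methoxyflavon-8-yl]benzoate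
Product: 21 4-(benzyloxy)-3-[5,7-bis(benzyloxy)-4′-methoxyflavon-8-yl]benzoic acid
Conditions: LiOH·H2O, THF/MeOH/H2O, 40 °C; then 1 M HCl
Reagents that add atoms: lithium hydroxide, [Li+].[OH-]
Why: Saponification (BAc2) of the unhindered methyl benzoate under mild conditions that a 5,7-dialkoxyflavone should tolerate.

Step 12
Reactants: 21 4-(benzyloxy)-3-[5,7-bis(benzyloxy)-4′-methoxyflavon-8-yl]benzoic acid; 2 1-[2,4-bis(benzyloxy)-6-hydroxyphenyl]ethanone
Product: 22 2-acetyl-3,5-bis(benzyloxy)phenyl 4-(benzyloxy)-3-[5,7-bis(benzyloxy)-4′-methoxyflavon-8-yl]benzoate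
Conditions: EDC·HCl, DMAP, CH2Cl2, rt
Reagents that add atoms: none
Why: Steglich-type carbodiimide esterification with DMAP as acyl-transfer catalyst acylates the chelated phenol of 2, the standard entry to Baker–Venkataraman substrates.

Step 13
Reactants: 22 2-acetyl-3,5-bis(benzyloxy)phenyl 4-(benzyloxy)-3-[5,7-bis(benzyloxy)-4′-methoxyflavon-8-yl]benzoate
Product: 23 1-[2,4-bis(benzyloxy)-6-hydroxyphenyl]-3-{4-(benzyloxy)-3-[5,7-bis(benzyloxy)-4′-methoxyflavon-8-yl]phenyl}propane-1,3-dione
Conditions: KOtBu (2.5 equiv), THF, 0 °C → rt; then 1 M HCl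
Reagents that add atoms: none
Why: Baker–Venkataraman rearrangement: the acetyl enolate attacks the neighbouring aryl ester intramolecularly (O→C acyl shift through a six-membered ring) to give the phenoxide of the 1,3-diketone, a fast process that a hindered alkoxide base should trigger without opening the existing pyranone.

Step 14
Reactants: 23 1-[2,4-bis(benzyloxy)-6-hydroxyphenyl]-3-{4-(benzyloxy)-3-[5,7-bis(benzyloxy)-4′-methoxyflavon-8-yl]phenyl}propane-1,3-dione
Product: 24 8-{2-(benzyloxy)-5-[5,7-bis(benzyloxy)-4-oxo-4H-chromen-2-yl]phenyl}-5,7-bis(benzyloxy)-2-(4-methoxyphenyl)-4H-chromen-4-one (penta-O-benzyl podocarpusflavone A)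
Conditions: NaOAc, AcOH, 110 °C
Reagents that add atoms: none
Why: Cyclodehydration of the 1-(2-hydroxyaryl)-1,3-diketone, as in step 5, closes the pyranone of the apigenin unit.

Step 15
Reactants: 24 penta-O-benzyl podocarpusflavone A
Product: 25 podocarpusflavone A
Conditions: H2 (1 atm), 10% Pd/C, THF/MeOH, rt
Reagents that add atoms: none
Why: Catalytic hydrogenolysis should cleave all five benzyl aryl ethers while the methyl ether and, at 1 atm and room temperature, the C2–C3 double bonds of both flavone units stay intact.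

**Compound list**

1 | 2,4,6-trihydroxyacetophenone | CC(=O)c1c(O)cc(O)cc1O | starting material
2 | 1-[2,4-bis(benzyloxy)-6-hydroxyphenyl]ethanone | CC(=O)c1c(O)cc(OCc2ccccc2)cc1OCc1ccccc1 | intermediate
3 | allyl bromide | C=CCBr | starting material
4 | 1-[2-(allyloxy)-4,6-bis(benzyloxy)phenyl]ethanone | CC(=O)c1c(OCC=C)cc(OCc2ccccc2)cc1OCc1ccccc1 | intermediate
5 | 2-acetyl-6-allyl-3,5-bis(benzyloxy)cyclohexa-2,4-dien-1-one (racemic, transient) | CC(=O)C1=C(OCc2ccccc2)C=C(OCc2ccccc2)C(CC=C)C1=O | intermediate
6 | 1-[3-allyl-4,6-bis(benzyloxy)-2-hydroxyphenyl]ethanone | CC(=O)c1c(O)c(CC=C)c(OCc2ccccc2)cc1OCc1ccccc1 | intermediate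
7 | 4-methoxybenzoyl chloride | COc1ccc(cc1)C(Cl)=O | starting material
8 | 1-[3-allyl-4,6-bis(benzyloxy)-2-hydroxyphenyl]-3-(4-methoxyphenyl)propane-1,3-dione | COc1ccc(cc1)C(=O)CC(=O)c1c(O)c(CC=C)c(OCc2ccccc2)cc1OCc1ccccc1 | intermediate
9 | 8-allyl-5,7-bis(benzyloxy)-4′-methoxyflavone | COc1ccc(cc1)-c1cc(=O)c2c(OCc3ccccc3)cc(OCc3ccccc3)c(CC=C)c2o1 | intermediate
10 | 5,7-bis(benzyloxy)-8-(2,3-dihydroxypropyl)-4′-methoxyflavone (racemic, transient) | COc1ccc(cc1)-c1cc(=O)c2c(OCc3ccccc3)cc(OCc3ccccc3)c(CC(O)CO)c2o1 | intermediate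
11 | [5,7-bis(benzyloxy)-4′-methoxyflavon-8-yl]acetaldehyde | COc1ccc(cc1)-c1cc(=O)c2c(OCc3ccccc3)cc(OCc3ccccc3)c(CC=O)c2o1 | intermediate
12 | [5,7-bis(benzyloxy)-4′-methoxyflavon-8-yl]acetic acid | COc1ccc(cc1)-c1cc(=O)c2c(OCc3ccccc3)cc(OCc3ccccc3)c(CC(=O)O)c2o1 | intermediate
13 | trimethylsilyl [5,7-bis(benzyloxy)-4′-methoxyflavon-8-yl]acetate | COc1ccc(cc1)-c1cc(=O)c2c(OCc3ccccc3)cc(OCc3ccccc3)c(CC(=O)O[Si](C)(C)C)c2o1 | intermediate
14 | 5,7-bis(benzyloxy)-8-[2,2-bis(trimethylsilyloxy)ethenyl]-4′-methoxyflavone | COc1ccc(cc1)-c1cc(=O)c2c(OCc3ccccc3)cc(OCc3ccccc3)c(C=C(O[Si](C)(C)C)O[Si](C)(C)C)c2o1 | intermediate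
15 | methyl coumalate (methyl 2-oxo-2H-pyran-5-carboxylate) | COC(=O)C1=COC(=O)C=C1 | starting material
16 | methyl 7-[5,7-bis(benzyloxy)-4′-methoxyflavon-8-yl]-3-oxo-8,8-bis(trimethylsilyloxy)-2-oxabicyclo[2.2.2]oct-5-ene-6-carboxylate (racemic, configuration at C7 not defined, transient) | COC(=O)C1=CC2C(=O)OC1C(c1c(OCc3ccccc3)cc(OCc3ccccc3)c3c(=O)cc(-c4ccc(OC)cc4)oc13)C2(O[Si](C)(C)C)O[Si](C)(C)C | intermediate
17 | methyl 3-[5,7-bis(benzyloxy)-4′-methoxyflavon-8-yl]-4,4-bis(trimethylsilyloxy)cyclohexa-1,5-diene-1-carboxylate (racemic, transient) | COC(=O)C1=CC(c2c(OCc3ccccc3)cc(OCc3ccccc3)c3c(=O)cc(-c4ccc(OC)cc4)oc23)C(O[Si](C)(C)C)(O[Si](C)(C)C)C=C1 | intermediate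
18 | methyl 3-[5,7-bis(benzyloxy)-4′-methoxyflavon-8-yl]-4-(trimethylsilyloxy)benzoate | COC(=O)c1ccc(O[Si](C)(C)C)c(c1)-c1c(OCc2ccccc2)cc(OCc2ccccc2)c2c(=O)cc(-c3ccc(OC)cc3)oc12 | intermediate
19 | methyl 3-[5,7-bis(benzyloxy)-4′-methoxyflavon-8-yl]-4-hydroxybenzoate | COC(=O)c1ccc(O)c(c1)-c1c(OCc2ccccc2)cc(OCc2ccccc2)c2c(=O)cc(-c3ccc(OC)cc3)oc12 | intermediate
20 | methyl 4-(benzyloxy)-3-[5,7-bis(benzyloxy)-4′-methoxyflavon-8-yl]benzoate | COC(=O)c1ccc(OCc2ccccc2)c(c1)-c1c(OCc2ccccc2)cc(OCc2ccccc2)c2c(=O)cc(-c3ccc(OC)cc3)oc12 | intermediate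
21 | 4-(benzyloxy)-3-[5,7-bis(benzyloxy)-4′-methoxyflavon-8-yl]benzoic acid | OC(=O)c1ccc(OCc2ccccc2)c(c1)-c1c(OCc2ccccc2)cc(OCc2ccccc2)c2c(=O)cc(-c3ccc(OC)cc3)oc12 | intermediate
22 | 2-acetyl-3,5-bis(benzyloxy)phenyl 4-(benzyloxy)-3-[5,7-bis(benzyloxy)-4′-methoxyflavon-8-yl]benzoate | CC(=O)c1c(OCc2ccccc2)cc(OCc2ccccc2)cc1OC(=O)c1ccc(OCc2ccccc2)c(c1)-c1c(OCc2ccccc2)cc(OCc2ccccc2)c2c(=O)cc(-c3ccc(OC)cc3)oc12 | intermediate
23 | 1-[2,4-bis(benzyloxy)-6-hydroxyphenyl]-3-{4-(benzyloxy)-3-[5,7-bis(benzyloxy)-4′-methoxyflavon-8-yl]phenyl}propane-1,3-dione | O=C(CC(=O)c1ccc(OCc2ccccc2)c(c1)-c1c(OCc2ccccc2)cc(OCc2ccccc2)c2c(=O)cc(-c3ccc(OC)cc3)oc12)c1c(O)cc(OCc2ccccc2)cc1OCc1ccccc1 | intermediate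
24 | 8-{2-(benzyloxy)-5-[5,7-bis(benzyloxy)-4-oxo-4H-chromen-2-yl]phenyl}-5,7-bis(benzyloxy)-2-(4-methoxyphenyl)-4H-chromen-4-one | COc1ccc(cc1)-c1cc(=O)c2c(OCc3ccccc3)cc(OCc3ccccc3)c(c2o1)-c1cc(ccc1OCc1ccccc1)-c1cc(=O)c2c(OCc3ccccc3)cc(OCc3ccccc3)cc2o1 | intermediate
25 | podocarpusflavone A | COc1ccc(-c2cc(=O)c3c(O)cc(O)c(-c4cc(-c5cc(=O)c6c(O)cc(O)cc6o5)ccc4O)c3o2)cc1 | target

**Step count**

Total steps: 15. Longest linear sequence: 15 (steps 1 to 15; compound 2 is made once and enters the chain again in step 12).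

**Steps most likely to fail**

Step 9. The cycloaddition may be too slow at the hindered benzylic carbon, so that the ketene acetal is lost first by protodesilylation, or the reaction may stop after conjugate addition at C6 with silyl transfer instead of ring closure. The fallback makes the C3′–C8 bond by Suzuki–Miyaura coupling; it sets out from 2 and 7 and comes back at 20.
- Acetophenone 2 is iodinated ortho to its free hydroxyl (benzyltrimethylammonium dichloroiodate, CaCO3, CH2Cl2/MeOH) to give 1-[4,6-bis(benzyloxy)-2-hydroxy-3-iodophenyl]ethanone F1.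
- Acylation with 7 under the conditions of step 4 gives 1-[4,6-bis(benzyloxy)-2-hydroxy-3-iodophenyl]-3-(4-methoxyphenyl)propane-1,3-dione F2, and cyclodehydration as in step 5 gives 5,7-bis(benzyloxy)-8-iodo-4′-methoxyflavone F3.
- Commercial methyl 4-hydroxy-3-iodobenzoate (COC(=O)c1ccc(O)c(I)c1) is benzylated (BnBr, K2CO3, DMF) to methyl 4-(benzyloxy)-3-iodobenzoate F4.
- Miyaura borylation (bis(pinacolato)diboron, Pd(dppf)Cl2, KOAc, dioxane, 90 °C) gives methyl 4-(benzyloxy)-3-(4,4,5,5-tetramethyl-1,3,2-dioxaborolan-2-yl)benzoate F5.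
- Coupling of F3 with F5 (Pd(PPh3)4, K3PO4, DMF/H2O, 90 °C) should give 20, from which steps 11 to 15 follow unchanged.

Step 15. Cleavage of the hindered benzyl ethers next to the biaryl axis may stay incomplete on a poorly soluble substrate, and prolonged hydrogenation may start to reduce the C2–C3 double bonds. The fallback sets out from 24 and comes back at 25 without any reduction: BCl3 with pentamethylbenzene as benzyl-cation scavenger in CH2Cl2 at −78 °C, then methanol. This Lewis-acid dealkylation should remove the benzyl ethers and leave the non-chelated aryl methyl ether; it makes no new compound (F0).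

Step 11. Hydroxide may add to C2 of the acacetin pyranone and open that ring, with possible retro-Claisen cleavage, in competition with the slow saponification of the electron-rich benzoate. The fallback sets out from 20 and comes back at 23, avoiding hydroxide altogether: a crossed Claisen condensation of ester 20 with the lithium dianion of 2 (LiN(SiMe3)2, THF, −78 °C → reflux) should give diketone 23 directly. Steps 11 to 13 are thereby replaced and no new compound is made (F0).

**Further compounds**

F1 | step 9 | 1-[4,6-bis(benzyloxy)-2-hydroxy-3-iodophenyl]ethanone | CC(=O)c1c(O)c(I)c(OCc2ccccc2)cc1OCc1ccccc1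
F2 | step 9 | 1-[4,6-bis(benzyloxy)-2-hydroxy-3-iodophenyl]-3-(4-methoxyphenyl)propane-1,3-dione | COc1ccc(cc1)C(=O)CC(=O)c1c(O)c(I)c(OCc2ccccc2)cc1OCc1ccccc1
F3 | step 9 | 5,7-bis(benzyloxy)-8-iodo-4′-methoxyflavone | COc1ccc(cc1)-c1cc(=O)c2c(OCc3ccccc3)cc(OCc3ccccc3)c(I)c2o1
F4 | step 9 | methyl 4-(benzyloxy)-3-iodobenzoate | COC(=O)c1ccc(OCc2ccccc2)c(I)c1
F5 | step 9 | methyl 4-(benzyloxy)-3-(4,4,5,5-tetramethyl-1,3,2-dioxaborolan-2-yl)benzoate | COC(=O)c1ccc(OCc2ccccc2)c(c1)B1OC(C)(C)C(C)(C)O1
F0 | step 15 | none | none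
F0 | step 11 | none | none
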